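Run gamma held 3.5 mol% of free catalyst and run alpha 5.5 mol%, on equal charges of substrate and partner, and your flask holds 2.5 mol%.

| setting | gamma | alpha | flask |
|---|---|---|---|
| substrate | 30 mM | 30 mM | 30 mM |
| partner | 1.5 equiv | 1.5 equiv | 1.50 equiv |
| free catalyst | 3.5 mol% | 5.5 mol% | 2.5 mol% |
| remark | run made earlier | run made earlier |  |

| run | time / min | target / % | substrate / % |
|---|---|---|---|
| gamma | 0.167 | 6 | 96 |
| gamma | 0.500 | 14 | 88 |
| gamma | 0.833 | 29 | 78 |
| gamma | 1.33 | 36 | 64 |
| gamma | 2.00 | 48 | 50 |
| gamma | 2.50 | 56 | 45 |
| gamma | 3.00 | 64 | 33 |
| alpha | 0.167 | 9 | 93 |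
| alpha | 0.500 | 24 | 78 |
| alpha | 0.833 | 36 | 62 |
| alpha | 1.33 | 49 | 47 |
| alpha | 2.00 | 68 | 32 |
| alpha | 2.50 | 74 | 21 |
| alpha | 3.00 | 80 | 18 |

(standard deviation of a reading: 2 percentage points)

- apparent order in free catalyst when 30% of the substrate are converted (percent change of the rate of making target for one percent more free catalyst charged)

How fast is each run? Take as its pace the logarithm of one over the fraction of substrate left, divided by the time, and read it at 2.00 min. Gamma has 50% left, a pace of 0.347 min⁻¹, and alpha has 32% left, a pace of 0.570 min⁻¹.

Does the pace grow in step with the catalyst? The paces stand at a ratio of 1.64 and the loadings at 1.57, so as read the pace rises a little faster than the loading, a reading that carries the scatter of 2 percentage points. The ratio of the two logarithms is 1.10: this is the catalyst slope, the percent change of pace for one percent more free catalyst charged, between these two loadings and at equal charges of substrate and partner.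

What does that slope mean for your flask? Stepping down from gamma, it gives a pace of 0.239 min⁻¹, so 30% conversion should come at 1.49 min, and the order you should expect is the slope itself.

The forecast puts the order lower than this slope, at 1: “I expect about first order”.

The flask gives an apparent order of 1.2 and reaches 30% conversion at 1.52 min.

    substrate + catalyst intermediate A → catalyst intermediate B (k = 86.0 M⁻¹ s⁻¹)
    partner + free catalyst → catalyst intermediate A (k = 6.14 M⁻¹ s⁻¹)
    catalyst intermediate C ⇌ free catalyst + target (K = 0.180 M, k = 8.23 s⁻¹)
    partner → decomposed reagent (k = 0.00308 s⁻¹)
    catalyst intermediate B ⇌ released group + catalyst intermediate C (K = 0.0290 M, k = 0.459 s⁻¹)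

Your time of 1.49 min stands beside that 1.52 min, and your slope of 1.10, a reading with the scatter of the runs, stands beside that order. The flask's order owes a part of its height to the conversion of partner into decomposed reagent: the same flask with that step taken away has an order of 1.0. At 0.978 min in the flask, partner goes to decomposed reagent at 1.1 times the rate at which it goes with free catalyst into catalyst intermediate A.

Readings and results were computed for substances that don't exist, noise included.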